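**Plan**

- Retrosynthesis: ring C is opened at C4–C4a (Friedel–Crafts acylation), then at O1–C2 (phenoxide addition to an aryl propiolate). The three-carbon chain is cut at C3–C4 (acetylide acylation) and C2–C3 (aldehyde dibromo-olefination). The 3'-OH is carried as an isopropyl ether.
- Forward: rings A and B are bought as 2,3,4-trimethoxyphenol and 3-hydroxy-4,5-dimethoxybenzaldehyde. The chain C2–C3–C4 is grown on the aldehyde carbon of ring B, ring A is attached through O1, ring C is closed, and the isopropyl group is removed last.
- Enabling feature: on ring A, C4a is the only hydrogen-bearing carbon ortho to O1 (the other ortho carbon, C8, carries a methoxy group) and it lies para to the C7 methoxy group. The acyl carbon C4, held on the O1–C2=C3 tether, can therefore bond only there, giving the six-membered ring C.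
- Stereochemistry: the target has no stereocentre. The only stereo element on the way is the C2=C3 enol ether geometry, set Z by anti addition and self-correcting in acid.

Key step: step 6

Remark: the phenoxide addition of step 4 is taken to give mainly the Z enol ether; any E isomer is carried along, because the two interconvert under the acid of step 6.

**Route**

Step 1
Reactants: 1 3-hydroxy-4,5-dimethoxybenzaldehyde
Product: 2 3-isopropoxy-4,5-dimethoxybenzaldehyde
Conditions: 2-bromopropane, K2CO3, DMF, 70 °C
Reagents that add atoms: 2-bromopropane, CC(C)Br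
Why: Williamson ether synthesis of the phenoxide with a secondary bromide in a dipolar aprotic solvent; the isopropyl ether tolerates organolithium, base and Brønsted acid and can later be removed beside methyl ethers.

Step 2
Reactants: 2 3-isopropoxy-4,5-dimethoxybenzaldehyde
Product: 3 5-(2,2-dibromoethenyl)-1-isopropoxy-2,3-dimethoxybenzene
Conditions: CBr4, PPh3, Zn dust, CH2Cl2, 25 °C; then 2, 25 °C
Reagents that add atoms: carbon tetrabromide, BrC(Br)(Br)Br
Why: Ramirez dibromo-olefination, the first stage of the Corey–Fuchs homologation; the ylide Ph3P=CBr2 formed from CBr4, PPh3 and Zn undergoes a Wittig reaction with the aryl aldehyde, forming C2–C3, while the ethers are inert.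

Step 3
Reactants: 3 5-(2,2-dibromoethenyl)-1-isopropoxy-2,3-dimethoxybenzene, 4 ethyl chloroformate
Product: 6 ethyl 3-(3-isopropoxy-4,5-dimethoxyphenyl)prop-2-ynoate, via lithium arylacetylide 5 (not isolated)
Conditions: n-BuLi (2.1 equiv), THF, −78 °C; then ClCO2Et, −78 °C to 0 °C
Reagents that add atoms: none
Why: Second stage of the Corey–Fuchs sequence; Li/Br exchange, Fritsch–Buttenberg–Wiechell-type rearrangement and deprotonation give the lithium acetylide, whose C-acylation by the chloroformate forms C3–C4, and at −78 °C the exchange should outrun ring metalation.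

Step 4
Reactants: 6 ethyl 3-(3-isopropoxy-4,5-dimethoxyphenyl)prop-2-ynoate, 7 2,3,4-trimethoxyphenol
Product: 8 ethyl (Z)-3-(3-isopropoxy-4,5-dimethoxyphenyl)-3-(2,3,4-trimethoxyphenoxy)prop-2-enoate
Conditions: K2CO3 (0.3 equiv), DMF, 80 °C
Reagents that add atoms: none
Why: Base-mediated oxa-Michael addition of the phenoxide to the β-carbon of the ynoate forms O1–C2, and anti protonation of the resulting vinyl anion should place the aryloxy group cis to the ester (Z); no stereocentre is formed.

Step 5
Reactants: 8 ethyl (Z)-3-(3-isopropoxy-4,5-dimethoxyphenyl)-3-(2,3,4-trimethoxyphenoxy)prop-2-enoate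
Product: 10 (Z)-3-(3-isopropoxy-4,5-dimethoxyphenyl)-3-(2,3,4-trimethoxyphenoxy)prop-2-enoic acid, via lithium carboxylate 9 (not isolated)
Conditions: LiOH·H2O, THF/MeOH/H2O, 40 °C; then cold 1 M HCl to pH 3
Reagents that add atoms: lithium hydroxide, [Li+].[OH-]
Why: Saponification of the ethyl ester by acyl–oxygen cleavage; the β-carbon is shielded by two aryl groups, and a cold, only mildly acidic work-up should spare the enol ether.

Step 6
Reactants: 10 (Z)-3-(3-isopropoxy-4,5-dimethoxyphenyl)-3-(2,3,4-trimethoxyphenoxy)prop-2-enoic acid
Product: 11 2-(3-isopropoxy-4,5-dimethoxyphenyl)-6,7,8-trimethoxy-4H-chromen-4-one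
Conditions: Eaton's reagent (P2O5 in MeSO3H, about 1:10 by weight), 25 to 50 °C; poured onto ice
Reagents that add atoms: none
Why: In Eaton's reagent the carboxyl group of 10 is dehydrated to an acylium ion held cis to the aryloxy ring; C4a of ring A attacks it, and loss of the C4a proton from the Wheland intermediate forms C4–C4a and the pyranone. The closest known reaction is the classical acid-mediated cyclisation of β-aryloxycinnamic and β-aryloxyacrylic acids to flavones and chromones, an intramolecular Friedel–Crafts acylation. Ring C closes in a six-membered mode that is exo with respect to the acylium C=O (6-exo-dig at the acyl carbon), with the C4a–C8a bond of ring A becoming part of the new ring. No stereocentre is created, and the enol ether geometry does not matter because the E and Z isomers interconvert by reversible protonation at C3. The step needs site selectivity, which ring A secures: C4a is the only hydrogen-bearing carbon ortho to O1 (C8 is methoxylated) and is activated by the para C7 methoxy group, whereas closure onto C2' or C6' of ring B would need the E isomer and a strained five-membered indenone-type transition state, so the equilibrating mixture should drain through the six-membered pathway. Partial loss of the isopropyl group in the medium would do no harm, since 11 and its free phenol both end as 13 after step 7.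

Step 7
Reactants: 11 2-(3-isopropoxy-4,5-dimethoxyphenyl)-6,7,8-trimethoxy-4H-chromen-4-one
Product: 13 2-(3-hydroxy-4,5-dimethoxyphenyl)-6,7,8-trimethoxy-4H-chromen-4-one, via aryloxydichloroborane 12 (not isolated)
Conditions: BCl3 (3 equiv), CH2Cl2, −78 °C to 0 °C; then H2O
Reagents that add atoms: none
Why: Lewis acid dealkylation of an aryl isopropyl ether; BCl3 binds the ether oxygen and the secondary alkyl group leaves as a cation-like fragment captured by chloride far faster than any methyl group is displaced at low temperature, no methoxy group sits peri or ortho to the C4 carbonyl (C5 bears hydrogen) to invite chelation-assisted demethylation, and hydrolysis of the aryloxyborane releases the phenol.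

**Compound list**

1 | 3-hydroxy-4,5-dimethoxybenzaldehyde | COc1cc(C=O)cc(O)c1OC | starting material
2 | 3-isopropoxy-4,5-dimethoxybenzaldehyde | COc1cc(C=O)cc(OC(C)C)c1OC | intermediate
3 | 5-(2,2-dibromoethenyl)-1-isopropoxy-2,3-dimethoxybenzene | COc1cc(C=C(Br)Br)cc(OC(C)C)c1OC | intermediate
4 | ethyl chloroformate | CCOC(Cl)=O | starting material
5 | lithium (3-isopropoxy-4,5-dimethoxyphenyl)acetylide | [Li]C#Cc1cc(OC)c(OC)c(OC(C)C)c1 | intermediate (not isolated)
6 | ethyl 3-(3-isopropoxy-4,5-dimethoxyphenyl)prop-2-ynoate | CCOC(=O)C#Cc1cc(OC)c(OC)c(OC(C)C)c1 | intermediate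
7 | 2,3,4-trimethoxyphenol | COc1ccc(O)c(OC)c1OC | starting material
8 | ethyl (Z)-3-(3-isopropoxy-4,5-dimethoxyphenyl)-3-(2,3,4-trimethoxyphenoxy)prop-2-enoate | CCOC(=O)/C=C(\Oc1ccc(OC)c(OC)c1OC)c1cc(OC)c(OC)c(OC(C)C)c1 | intermediate
9 | lithium (Z)-3-(3-isopropoxy-4,5-dimethoxyphenyl)-3-(2,3,4-trimethoxyphenoxy)prop-2-enoate | [Li+].[O-]C(=O)/C=C(\Oc1ccc(OC)c(OC)c1OC)c1cc(OC)c(OC)c(OC(C)C)c1 | intermediate (not isolated)
10 | (Z)-3-(3-isopropoxy-4,5-dimethoxyphenyl)-3-(2,3,4-trimethoxyphenoxy)prop-2-enoic acid | OC(=O)/C=C(\Oc1ccc(OC)c(OC)c1OC)c1cc(OC)c(OC)c(OC(C)C)c1 | intermediate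
11 | 2-(3-isopropoxy-4,5-dimethoxyphenyl)-6,7,8-trimethoxy-4H-chromen-4-one | COc1cc(-c2cc(=O)c3cc(OC)c(OC)c(OC)c3o2)cc(OC(C)C)c1OC | intermediate
12 | 2-[3-(dichloroboranyloxy)-4,5-dimethoxyphenyl]-6,7,8-trimethoxy-4H-chromen-4-one | COc1cc(-c2cc(=O)c3cc(OC)c(OC)c(OC)c3o2)cc(OB(Cl)Cl)c1OC | intermediate (not isolated)
13 | 2-(3-hydroxy-4,5-dimethoxyphenyl)-6,7,8-trimethoxy-4H-chromen-4-one | COc1cc(-c2cc(=O)c3cc(OC)c(OC)c(OC)c3o2)cc(O)c1OC | target

**Count and risks**

Total step count: 7. Longest linear sequence: 7 steps (1 to 13).

Steps most likely to fail: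

Step 6. What may go wrong: ring closure onto ring B from the E isomer (a five-membered closure at C2' or C6', both alkoxy-activated), acid cleavage of the aryl vinyl ether (reversal of the conjugate addition, or hydrolysis on quenching), or sulfonation of the electron-rich rings. The fallback builds the pyranone by a chalcone route and sets out from 7 and 2. Ortho C-acetylation of 7 with AcOH and BF3·OEt2 at 90 °C should give 1-(2-hydroxy-3,4,5-trimethoxyphenyl)ethan-1-one F1, the hydroxyl group directing to its only free ortho carbon. Claisen–Schmidt condensation of F1 with aldehyde 2 (KOH, EtOH, 25 °C) should give (E)-1-(2-hydroxy-3,4,5-trimethoxyphenyl)-3-(3-isopropoxy-4,5-dimethoxyphenyl)prop-2-en-1-one F2. Oxidative cyclisation of the 2'-hydroxychalcone with catalytic I2 in DMSO at 130 °C would close ring C, and the route is rejoined at 11.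

Step 4. What may go wrong: slow or reversible conjugate addition of the hindered, ortho-substituted phenoxide to an ynoate whose β-carbon is deactivated by the electron-rich ring B, with base-induced degradation of the ynoate competing. The fallback sets out from 6. Anti hydroiodination with NaI in AcOH at 80 °C should give ethyl (Z)-3-iodo-3-(3-isopropoxy-4,5-dimethoxyphenyl)prop-2-enoate F3. An Ullmann-type vinyl C–O coupling of F3 with 7 (CuI, 1,10-phenanthroline, Cs2CO3, toluene, 90 °C) would replace iodide by the aryloxy group with retention of geometry, and the route is rejoined at 8.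

Step 5. What may go wrong: attack of hydroxide at the β-carbon (the future C2) with expulsion of the aryloxide, sluggish hydrolysis of the deactivated vinylogous carbonate carbonyl, or hydrolysis of the enol ether during acidification. The fallback avoids hydroxide by using an acid-cleavable ester and sets out from 3. The lithium acetylide 5, generated as in step 3, is quenched with di-tert-butyl dicarbonate to give tert-butyl 3-(3-isopropoxy-4,5-dimethoxyphenyl)prop-2-ynoate F4. Addition of 7 under the conditions of step 4 should give tert-butyl (Z)-3-(3-isopropoxy-4,5-dimethoxyphenyl)-3-(2,3,4-trimethoxyphenoxy)prop-2-enoate F5. CF3CO2H in CH2Cl2 at 0 to 25 °C would remove the tert-butyl group as 2-methylpropene under anhydrous conditions, and the route is rejoined at 10.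

**Further compounds**

F1 | step 6 | 1-(2-hydroxy-3,4,5-trimethoxyphenyl)ethan-1-one | CC(=O)c1cc(OC)c(OC)c(OC)c1O
F2 | step 6 | (E)-1-(2-hydroxy-3,4,5-trimethoxyphenyl)-3-(3-isopropoxy-4,5-dimethoxyphenyl)prop-2-en-1-one | COc1cc(/C=C/C(=O)c2cc(OC)c(OC)c(OC)c2O)cc(OC(C)C)c1OC
F3 | step 4 | ethyl (Z)-3-iodo-3-(3-isopropoxy-4,5-dimethoxyphenyl)prop-2-enoate | CCOC(=O)/C=C(\I)c1cc(OC)c(OC)c(OC(C)C)c1
F4 | step 5 | tert-butyl 3-(3-isopropoxy-4,5-dimethoxyphenyl)prop-2-ynoate | CC(C)(C)OC(=O)C#Cc1cc(OC)c(OC)c(OC(C)C)c1
F5 | step 5 | tert-butyl (Z)-3-(3-isopropoxy-4,5-dimethoxyphenyl)-3-(2,3,4-trimethoxyphenoxy)prop-2-enoate | CC(C)(C)OC(=O)/C=C(\Oc1ccc(OC)c(OC)c1OC)c1cc(OC)c(OC)c(OC(C)C)c1
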